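**Retrosynthetic overview** (azulene numbering: C1, C2, C3(OH)(iPr), C3a(H), C4(O‑ester), C5, C6(OH)(CH3), C7=C8, C8a(CH3); α = face of H‑3a, β = face of the C8a methyl)
1. Last operations: acylation of the C4 hydroxyl and one global desilylation. The C4–O and C3a–H bonds come from a syn hydrosilylation of a C3a=C4 alkene delivered from the α‑oriented C6 oxygen, followed by Tamao–Fleming oxidation.
2. Key disconnection: C4–C5 and C3a–C8a, made together by a Rh(I) [5+2] cycloaddition of a terminal alkyne (C3a≡C4) with an alkenylcyclopropane. The five‑ and seven‑membered rings form in the same operation.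
3. Enabling feature: the C8a–C8=C7–C6–C5 segment of the seven‑membered ring, with C6 as a carbinol carbon, is the opened form of a 2‑alkoxy‑2‑methyl‑1‑alkenylcyclopropane (ring C5–C6–C7). The strained C7–C5 bond is the one cut, and the three‑atom tether C3–C2–C1 becomes the five‑membered ring.
4. The precursor is assembled at C8a by two stereospecific couplings of a gem‑dichloroalkene: C1–C8a (B‑alkyl Suzuki), then C8a–CH3 (Negishi).
5. Ring order: cyclopropane (step 3, sacrificial), then both carbocycles (step 16), then a temporary oxasilolane bridge (step 18). The C6 stereocentre comes from an asymmetric Simmons–Smith reaction and the C3 stereocentre from a Sharpless epoxidation.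

Key step: step 16

Remark: ethyl but‑2‑ynoate, 4‑methoxybenzyl alcohol, 3‑methylbut‑1‑yne, ethyl chloroformate and 4‑[(tert‑butyldimethylsilyl)oxy]benzoic acid are taken as commercial; PMB = 4‑methoxybenzyl, TES = triethylsilyl.

**Step 1**
Reactants: 1 ethyl but‑2‑ynoate; 2 4‑methoxybenzyl alcohol
Product: 3 ethyl (2E)‑3‑[(4‑methoxybenzyl)oxy]but‑2‑enoate
Conditions: PMe3 (10 mol %), CH2Cl2, 0 °C→rt
Reagents that add atoms: none
Why: Phosphine‑catalysed oxa‑Michael addition of the alcohol to the ynoate should give the thermodynamically preferred (E)‑β‑alkoxycrotonate, which fixes the trans relationship of the ether oxygen and the future CH2OH group.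

**Step 2**
Reactants: 3 ethyl (2E)‑3‑[(4‑methoxybenzyl)oxy]but‑2‑enoate
Product: 4 (2E)‑3‑[(4‑methoxybenzyl)oxy]but‑2‑en‑1‑ol
Conditions: DIBAL‑H (2.2 equiv), CH2Cl2, −78 °C; Rochelle salt work‑up
Reagents that add atoms: none
Why: DIBAL‑H 1,2‑reduction of the ester should leave the enol ether intact, and the neutral work‑up avoids hydrolysis of the acid‑labile β‑alkoxy allylic alcohol.

**Step 3**
Reactants: 4 (2E)‑3‑[(4‑methoxybenzyl)oxy]but‑2‑en‑1‑ol
Product: 5 [(1S,2R)‑2‑[(4‑methoxybenzyl)oxy]‑2‑methylcyclopropyl]methanol (CH2OH cis to CH3)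
Conditions: Et2Zn, CH2I2, DME (gives Zn(CH2I)2·DME); (4S,5S)‑2‑butyl‑N,N,N′,N′‑tetramethyl‑1,3,2‑dioxaborolane‑4,5‑dicarboxamide (1.2 equiv), CH2Cl2, −10 °C→rt
Reagents that add atoms: diiodomethane, ICI
Why: In this dioxaborolane‑mediated asymmetric Simmons–Smith cyclopropanation the zinc alkoxide directs CH2 to one face of the electron‑rich alkene, the (E)‑geometry is transferred stereospecifically (CH2OH cis to CH3, trans to OPMB), and the (S,S)‑ligand is chosen to give the (1S,2R) enantiomer that becomes C6 of the target.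

**Step 4**
Reactants: 5 [(1S,2R)‑2‑[(4‑methoxybenzyl)oxy]‑2‑methylcyclopropyl]methanol
Product: 6 (1R,2R)‑2‑[(4‑methoxybenzyl)oxy]‑2‑methylcyclopropane‑1‑carbaldehyde
Conditions: Dess–Martin periodinane, NaHCO3, CH2Cl2, 0 °C; used directly
Reagents that add atoms: none
Why: Buffered Dess–Martin oxidation should give the aldehyde without acid that could open the donor‑substituted cyclopropane or base that could epimerise it.

**Step 5**
Reactants: 6 (1R,2R)‑2‑[(4‑methoxybenzyl)oxy]‑2‑methylcyclopropane‑1‑carbaldehyde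
Product: 7 (1R,2S)‑2‑(2,2‑dichloroethenyl)‑1‑methylcyclopropyl 4‑methoxybenzyl ether
Conditions: Cl3CP(O)(OEt)2, n‑BuLi, THF/Et2O, −100 °C; then 6, −100 °C→rt
Reagents that add atoms: diethyl (trichloromethyl)phosphonate, CCOP(=O)(OCC)C(Cl)(Cl)Cl
Why: Horner–Wadsworth–Emmons‑type dichloromethylenation with the lithiated dichloromethylphosphonate should give the gem‑dichloroalkene under cold basic conditions that the alkoxycyclopropane tolerates.

**Step 6**
Reactants: 8 3‑methylbut‑1‑yne; 9 ethyl chloroformate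
Product: 10 ethyl 4‑methylpent‑2‑ynoate
Conditions: n‑BuLi, THF, −78 °C; then 9, −78→0 °C
Reagents that add atoms: none
Why: Acylation of the lithium acetylide with a chloroformate is the standard route to 2‑ynoates.

**Step 7**
Reactants: 10 ethyl 4‑methylpent‑2‑ynoate
Product: 11 ethyl (2E)‑3‑(propan‑2‑yl)penta‑2,4‑dienoate
Conditions: CH2=CHMgBr, CuBr·SMe2, THF, −78 °C; NH4Cl/MeOH quench at −78 °C
Reagents that add atoms: vinylmagnesium bromide, C=C[Mg]Br
Why: syn‑Carbocupration of the ynoate and cold protonation should place vinyl and H cis (vinyl trans to CO2Et), the alkene geometry that the later epoxidation converts into the C3 configuration.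

**Step 8**
Reactants: 11 ethyl (2E)‑3‑(propan‑2‑yl)penta‑2,4‑dienoate
Product: 12 (2E)‑3‑(propan‑2‑yl)penta‑2,4‑dien‑1‑ol
Conditions: DIBAL‑H (2.2 equiv), CH2Cl2, −78 °C
Reagents that add atoms: none
Why: DIBAL‑H should reduce the dienoate to the allylic alcohol by 1,2‑reduction without conjugate reduction.

**Step 9**
Reactants: 12 (2E)‑3‑(propan‑2‑yl)penta‑2,4‑dien‑1‑ol
Product: 13 [(2S,3S)‑3‑ethenyl‑3‑(propan‑2‑yl)oxiran‑2‑yl]methanol
Conditions: Ti(OiPr)4 (10 mol %), L‑(+)‑diisopropyl tartrate (12 mol %), t‑BuOOH, 4 Å MS, CH2Cl2, −20 °C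
Reagents that add atoms: tert‑butyl hydroperoxide, CC(C)(C)OO
Why: Sharpless asymmetric epoxidation acts only on the allylic‑alcohol double bond, and with L‑(+)‑tartrate the usual facial rule (the same sense as for geraniol) should give the (2S,3S)‑epoxide whose C3 becomes the tertiary carbinol centre.

**Step 10**
Reactants: 13 [(2S,3S)‑3‑ethenyl‑3‑(propan‑2‑yl)oxiran‑2‑yl]methanol
Product: 14 (2R,3S)‑2‑(chloromethyl)‑3‑ethenyl‑3‑(propan‑2‑yl)oxirane
Conditions: PPh3, N‑chlorosuccinimide, NaHCO3, CH2Cl2, 0 °C→rt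
Reagents that add atoms: N‑chlorosuccinimide, ClN1C(=O)CCC1=O
Why: Appel‑type chlorination of the primary alcohol under neutral conditions should leave the acid‑sensitive vinyl epoxide untouched.

**Step 11**
Reactants: 14 (2R,3S)‑2‑(chloromethyl)‑3‑ethenyl‑3‑(propan‑2‑yl)oxirane
Product: 17 (3S)‑3‑(propan‑2‑yl)‑5‑(trimethylsilyl)pent‑1‑en‑4‑yn‑3‑ol, via dilithium alkoxide–acetylide 15 (not isolated), via O,C‑bis(trimethylsilyl) derivative 16 (not isolated)
Conditions: LDA (3.3 equiv), THF, −78→−30 °C; TMSCl (2.5 equiv), −78 °C→rt; aqueous citric acid/MeOH work‑up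
Reagents that add atoms: chlorotrimethylsilane, C[Si](C)(C)Cl
Why: Base‑induced double elimination of the 2,3‑epoxy chloride (epoxide opening to a chloro‑allylic alkoxide, then dehydrochlorination) should give the tertiary propargylic alcohol with the C–O stereocentre untouched, and silylation of the dianion followed by mild acid leaves only the C‑silyl group that masks the alkyne.

**Step 12**
Reactants: 17 (3S)‑3‑(propan‑2‑yl)‑5‑(trimethylsilyl)pent‑1‑en‑4‑yn‑3‑ol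
Product: 18 triethyl{[(3S)‑3‑(propan‑2‑yl)‑5‑(trimethylsilyl)pent‑1‑en‑4‑yn‑3‑yl]oxy}silane
Conditions: TESOTf, 2,6‑lutidine, CH2Cl2, 0 °C
Reagents that add atoms: triethylsilyl trifluoromethanesulfonate, CC[Si](CC)(CC)OS(=O)(=O)C(F)(F)F
Why: The silyl triflate should silylate the hindered tertiary alcohol, which keeps this oxygen inert to the borane and zinc reagents and prevents it from acting as a competing tether in step 18.

**Step 13**
Reactants: 18 triethyl{[(3S)‑3‑(propan‑2‑yl)‑5‑(trimethylsilyl)pent‑1‑en‑4‑yn‑3‑yl]oxy}silane; 7 (1R,2S)‑2‑(2,2‑dichloroethenyl)‑1‑methylcyclopropyl 4‑methoxybenzyl ether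
Product: 20 {[(3R,6Z)‑6‑chloro‑7‑{(1S,2R)‑2‑[(4‑methoxybenzyl)oxy]‑2‑methylcyclopropyl}‑3‑(propan‑2‑yl)‑1‑(trimethylsilyl)hept‑6‑en‑1‑yn‑3‑yl]oxy}(triethyl)silane, via B‑alkyl‑9‑borabicyclononane 19 (not isolated)
Conditions: 9‑BBN, THF, 0 °C→rt; then 7, Pd2(dba)3 (2.5 mol %), Xantphos (5 mol %), aq. K3PO4, THF, 60 °C
Reagents that add atoms: none
Why: 9‑BBN should hydroborate only the monosubstituted alkene at its terminal carbon, and the B‑alkyl Suzuki–Miyaura coupling of a gem‑dichloroalkene is expected at the less hindered C–Cl bond trans to the cyclopropane, giving the (Z)‑chloroalkene.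

**Step 14**
Reactants: 20 the (6Z)‑chloroalkene
Product: 21 {[(3R,6E)‑7‑{(1S,2R)‑2‑[(4‑methoxybenzyl)oxy]‑2‑methylcyclopropyl}‑6‑methyl‑3‑(propan‑2‑yl)‑1‑(trimethylsilyl)hept‑6‑en‑1‑yn‑3‑yl]oxy}(triethyl)silane
Conditions: Me2Zn, Pd(t‑Bu3P)2 (5 mol %), THF, 0 °C→rt
Reagents that add atoms: dimethylzinc, C[Zn]C
Why: Negishi methylation of the alkenyl chloride with a bulky‑phosphine palladium catalyst should proceed with retention, so the methyl group ends cis to the cyclopropane and the chain trans, giving the (E)‑trisubstituted alkene.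

**Step 15**
Reactants: 21 the C‑silyl alkyne
Product: 22 {[(3R,6E)‑7‑{(1S,2R)‑2‑[(4‑methoxybenzyl)oxy]‑2‑methylcyclopropyl}‑6‑methyl‑3‑(propan‑2‑yl)hept‑6‑en‑1‑yn‑3‑yl]oxy}(triethyl)silane
Conditions: K2CO3, MeOH, rt
Reagents that add atoms: none
Why: Mild methanolysis should cleave only the C(sp)–SiMe3 bond, leaving the tertiary TES ether and the PMB ether in place.

**Step 16**
Reactants: 22 the alkyne‑tethered alkenylcyclopropane
Product: 23 (3R,6R,8aR)‑6‑[(4‑methoxybenzyl)oxy]‑6,8a‑dimethyl‑3‑(propan‑2‑yl)‑3‑[(triethylsilyl)oxy]‑1,2,3,5,6,8a‑hexahydroazulene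
Conditions: [Rh(CO)2Cl]2 (5 mol %), degassed toluene (0.02 M), 80 °C
Reagents that add atoms: none
Why: Rh(I) bound to the alkenylcyclopropane should insert into the CH2‑terminated C7–C5 bond with release of ring strain to give a σ,π‑allyl rhodacycle, the tethered alkyne then inserts at the allyl terminus C8a, and C(sp2)–C(sp3) reductive elimination joins C4 to C5. The closest known reaction type is the intramolecular Rh(I)‑catalysed [5+2] cycloaddition of alkyne‑tethered vinylcyclopropanes, which includes 1,2‑disubstituted cyclopropanes and alkenes that generate quaternary ring‑fusion carbons. The five‑membered ring closes through the three‑atom tether C3–C2–C1 as C3a–C8a forms, and the seven‑membered ring closes by union of the five‑carbon unit C8a–C8=C7–C6–C5 with C4=C3a. The only new stereocentre, C8a, is controlled by the cyclopropane: bonding at C8a occurs on the alkene face syn to the breaking C7–C5 bond, so the (E)‑alkene (CH3 cis to the ring) and the cyclopropane with CH3 cis to the alkenyl group place both methyl groups on the same face, while C6 and C3 pass through unchanged. The step needs cleavage of the cyclopropane bond that ends at CH2 rather than at C6, which the full substitution at C6 should secure, and a cis C7=C8 bond, which the ring enforces. The gem‑disubstituted C3 in the tether should favour cyclisation over alkyne oligomerisation.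

**Step 17**
Reactants: 23 the PMB‑protected cycloadduct
Product: 24 (3R,6R,8aR)‑6,8a‑dimethyl‑3‑(propan‑2‑yl)‑3‑[(triethylsilyl)oxy]‑1,2,3,5,6,8a‑hexahydroazulen‑6‑ol
Conditions: DDQ, CH2Cl2/pH 7 buffer, 0 °C
Reagents that add atoms: none
Why: Oxidative cleavage of the PMB ether with buffered DDQ should free the tertiary allylic alcohol without acid‑induced ionisation, and the quaternary C8a prevents dehydrogenation of the skipped diene.

**Step 18**
Reactants: 24 the C6 tertiary alcohol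
Product: 27 (3R,3aS,4S,6R,8aR)‑6,8a‑dimethyl‑3‑(propan‑2‑yl)‑3‑[(triethylsilyl)oxy]‑1,2,3,3a,4,5,6,8a‑octahydroazulene‑4,6‑diol, via dimethylsilyl ether 25 (not isolated), via bridged oxasilolane 26 (not isolated)
Conditions: Me2SiHCl, Et3N, DMAP (cat.), CH2Cl2, 0 °C→rt, filter, concentrate; Karstedt catalyst (1 mol %), toluene, 60 °C; then KF, KHCO3, 30 % H2O2, THF/MeOH, rt
Reagents that add atoms: hydrogen peroxide, OO
Why: In this Tamao‑type intramolecular hydrosilylation the Si–H group tethered to the α‑oriented C6 oxygen can reach only the α‑face of C4 (1,3‑cis bridge), so syn addition should place Si on C4 and H on C3a on the α‑face (trans ring fusion), and Tamao–Fleming oxidation then replaces C–Si by C–OH with retention and frees the C6 hydroxyl.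

**Step 19**
Reactants: 27 the 4,6‑diol; 28 4‑[(tert‑butyldimethylsilyl)oxy]benzoic acid
Product: 29 (3R,3aS,4S,6R,8aR)‑6‑hydroxy‑6,8a‑dimethyl‑3‑(propan‑2‑yl)‑3‑[(triethylsilyl)oxy]‑1,2,3,3a,4,5,6,8a‑octahydroazulen‑4‑yl 4‑[(tert‑butyldimethylsilyl)oxy]benzoate
Conditions: DCC, DMAP, CH2Cl2, rt
Reagents that add atoms: none
Why: Steglich esterification should acylate the only secondary hydroxyl, since the tertiary C6 alcohol and the silylated C3 oxygen do not react under these conditions.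

**Step 20**
Reactants: 29 the bis‑silylated ester
Product: 30 (3R,3aS,4S,6R,8aR)‑3,6‑dihydroxy‑6,8a‑dimethyl‑3‑(propan‑2‑yl)‑1,2,3,3a,4,5,6,8a‑octahydroazulen‑4‑yl 4‑hydroxybenzoate
Conditions: HF·pyridine, pyridine, THF, 0 °C→rt
Reagents that add atoms: none
Why: Buffered fluoride should cleave the aryl TBS ether and the tertiary TES ether in one operation without touching the ester or the tertiary allylic alcohol, giving the target.

**Compound list**
1 | ethyl but‑2‑ynoate | CCOC(=O)C#CC | starting material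
2 | 4‑methoxybenzyl alcohol | COc1ccc(CO)cc1 | starting material
3 | ethyl (2E)‑3‑[(4‑methoxybenzyl)oxy]but‑2‑enoate | CCOC(=O)/C=C(\C)OCc1ccc(OC)cc1 | intermediate
4 | (2E)‑3‑[(4‑methoxybenzyl)oxy]but‑2‑en‑1‑ol | OC/C=C(\C)OCc1ccc(OC)cc1 | intermediate
5 | [(1S,2R)‑2‑[(4‑methoxybenzyl)oxy]‑2‑methylcyclopropyl]methanol | OC[C@@H]1C[C@@]1(C)OCc1ccc(OC)cc1 | intermediate
6 | (1R,2R)‑2‑[(4‑methoxybenzyl)oxy]‑2‑methylcyclopropane‑1‑carbaldehyde | O=C[C@@H]1C[C@@]1(C)OCc1ccc(OC)cc1 | intermediate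
7 | (1R,2S)‑2‑(2,2‑dichloroethenyl)‑1‑methylcyclopropyl 4‑methoxybenzyl ether | ClC(Cl)=C[C@@H]1C[C@@]1(C)OCc1ccc(OC)cc1 | intermediate
8 | 3‑methylbut‑1‑yne | CC(C)C#C | starting material
9 | ethyl chloroformate | CCOC(=O)Cl | starting material
10 | ethyl 4‑methylpent‑2‑ynoate | CCOC(=O)C#CC(C)C | intermediate
11 | ethyl (2E)‑3‑(propan‑2‑yl)penta‑2,4‑dienoate | C=C/C(C(C)C)=C/C(=O)OCC | intermediate
12 | (2E)‑3‑(propan‑2‑yl)penta‑2,4‑dien‑1‑ol | C=C/C(C(C)C)=C/CO | intermediate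
13 | [(2S,3S)‑3‑ethenyl‑3‑(propan‑2‑yl)oxiran‑2‑yl]methanol | OC[C@@H]1O[C@]1(C=C)C(C)C | intermediate
14 | (2R,3S)‑2‑(chloromethyl)‑3‑ethenyl‑3‑(propan‑2‑yl)oxirane | ClC[C@@H]1O[C@]1(C=C)C(C)C | intermediate
15 | dilithium alkoxide–acetylide of (3S)‑3‑(propan‑2‑yl)pent‑1‑en‑4‑yn‑3‑ol | CC(C)[C@@](O[Li])(C#C[Li])C=C | intermediate
16 | trimethyl{[(3S)‑3‑(propan‑2‑yl)‑5‑(trimethylsilyl)pent‑1‑en‑4‑yn‑3‑yl]oxy}silane | CC(C)[C@@](O[Si](C)(C)C)(C#C[Si](C)(C)C)C=C | intermediate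
17 | (3S)‑3‑(propan‑2‑yl)‑5‑(trimethylsilyl)pent‑1‑en‑4‑yn‑3‑ol | CC(C)[C@@](O)(C#C[Si](C)(C)C)C=C | intermediate
18 | triethyl{[(3S)‑3‑(propan‑2‑yl)‑5‑(trimethylsilyl)pent‑1‑en‑4‑yn‑3‑yl]oxy}silane | CC(C)[C@@](O[Si](CC)(CC)CC)(C#C[Si](C)(C)C)C=C | intermediate
19 | 9‑{(3R)‑4‑methyl‑3‑[(triethylsilyl)oxy]‑3‑[(trimethylsilyl)ethynyl]pentyl}‑9‑borabicyclo[3.3.1]nonane | CC(C)[C@@](O[Si](CC)(CC)CC)(C#C[Si](C)(C)C)CCB1C2CCCC1CCC2 | intermediate
20 | {[(3R,6Z)‑6‑chloro‑7‑{(1S,2R)‑2‑[(4‑methoxybenzyl)oxy]‑2‑methylcyclopropyl}‑3‑(propan‑2‑yl)‑1‑(trimethylsilyl)hept‑6‑en‑1‑yn‑3‑yl]oxy}(triethyl)silane | CC(C)[C@@](O[Si](CC)(CC)CC)(C#C[Si](C)(C)C)CC/C(Cl)=C/[C@@H]1C[C@@]1(C)OCc1ccc(OC)cc1 | intermediate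
21 | {[(3R,6E)‑7‑{(1S,2R)‑2‑[(4‑methoxybenzyl)oxy]‑2‑methylcyclopropyl}‑6‑methyl‑3‑(propan‑2‑yl)‑1‑(trimethylsilyl)hept‑6‑en‑1‑yn‑3‑yl]oxy}(triethyl)silane | CC(C)[C@@](O[Si](CC)(CC)CC)(C#C[Si](C)(C)C)CC/C(C)=C/[C@@H]1C[C@@]1(C)OCc1ccc(OC)cc1 | intermediate
22 | {[(3R,6E)‑7‑{(1S,2R)‑2‑[(4‑methoxybenzyl)oxy]‑2‑methylcyclopropyl}‑6‑methyl‑3‑(propan‑2‑yl)hept‑6‑en‑1‑yn‑3‑yl]oxy}(triethyl)silane | CC(C)[C@@](O[Si](CC)(CC)CC)(C#C)CC/C(C)=C/[C@@H]1C[C@@]1(C)OCc1ccc(OC)cc1 | intermediate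
23 | (3R,6R,8aR)‑6‑[(4‑methoxybenzyl)oxy]‑6,8a‑dimethyl‑3‑(propan‑2‑yl)‑3‑[(triethylsilyl)oxy]‑1,2,3,5,6,8a‑hexahydroazulene | CC(C)[C@]1(O[Si](CC)(CC)CC)CC[C@]2(C)C=C[C@](C)(OCc3ccc(OC)cc3)CC=C12 | intermediate
24 | (3R,6R,8aR)‑6,8a‑dimethyl‑3‑(propan‑2‑yl)‑3‑[(triethylsilyl)oxy]‑1,2,3,5,6,8a‑hexahydroazulen‑6‑ol | CC(C)[C@]1(O[Si](CC)(CC)CC)CC[C@]2(C)C=C[C@](C)(O)CC=C12 | intermediate
25 | O6‑dimethylsilyl ether of 24 | CC(C)[C@]1(O[Si](CC)(CC)CC)CC[C@]2(C)C=C[C@](C)(O[SiH](C)C)CC=C12 | intermediate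
26 | bridged oxasilolane (C6–O–SiMe2–C4 on the α‑face, H‑3a α, C3–OTES retained) | CC(C)[C@]1(O[Si](CC)(CC)CC)CC[C@]2(C)C=C[C@](C)(O3)C[C@H]([Si]3(C)C)[C@H]21 | intermediate
27 | (3R,3aS,4S,6R,8aR)‑6,8a‑dimethyl‑3‑(propan‑2‑yl)‑3‑[(triethylsilyl)oxy]‑1,2,3,3a,4,5,6,8a‑octahydroazulene‑4,6‑diol | CC(C)[C@]1(O[Si](CC)(CC)CC)CC[C@]2(C)C=C[C@](C)(O)C[C@H](O)[C@H]21 | intermediate
28 | 4‑[(tert‑butyldimethylsilyl)oxy]benzoic acid | CC(C)(C)[Si](C)(C)Oc1ccc(cc1)C(=O)O | starting material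
29 | (3R,3aS,4S,6R,8aR)‑6‑hydroxy‑6,8a‑dimethyl‑3‑(propan‑2‑yl)‑3‑[(triethylsilyl)oxy]‑1,2,3,3a,4,5,6,8a‑octahydroazulen‑4‑yl 4‑[(tert‑butyldimethylsilyl)oxy]benzoate | CC(C)[C@]1(O[Si](CC)(CC)CC)CC[C@]2(C)C=C[C@](C)(O)C[C@H](OC(=O)c3ccc(O[Si](C)(C)C(C)(C)C)cc3)[C@H]21 | intermediate
30 | (3R,3aS,4S,6R,8aR)‑3,6‑dihydroxy‑6,8a‑dimethyl‑3‑(propan‑2‑yl)‑1,2,3,3a,4,5,6,8a‑octahydroazulen‑4‑yl 4‑hydroxybenzoate | CC(C)[C@]1(O)CC[C@]2(C)C=C[C@](C)(O)C[C@H](OC(=O)c3ccc(O)cc3)[C@H]21 | target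

**Total step count:** 20
**Longest linear sequence:** 15 steps (steps 6–20, from 3‑methylbut‑1‑yne)

**Steps most likely to fail**

Step 16 (key cycloaddition). C3a–C8a bond formation joins an alkyne carbon that sits next to the fully substituted C3 to an alkene carbon that becomes quaternary and carries an inward‑pointing methyl group. Alkyne insertion into the rhodacycle may therefore be too slow, so that the alkoxycyclopropane isomerises or the alkyne oligomerises first. The fallback carries C3 through the cycloaddition as a flat, activating carbonyl and installs the isopropyl carbinol afterwards; it sets out from 7 and returns at 23. Trans‑selective Negishi monoalkylation of 7 with commercial (3‑ethoxy‑3‑oxopropyl)zinc bromide (Pd(DPEphos)Cl2, THF) should give the chloro ester F1. Methylation with Me2Zn/Pd(t‑Bu3P)2 then gives the (E)‑ester F2. MeNH(OMe)·HCl with i‑PrMgCl gives the Weinreb amide F3, and ethynylmagnesium bromide gives the ynone F4. The Rh(I) [5+2] cycloaddition of this conjugated ynone, a more reactive and less hindered two‑carbon partner, should give the bicyclic dienone F5. 1,2‑Addition of i‑PrLi/CeCl3 to the ketone, expected from the face opposite the C8a methyl group, gives the tertiary alcohol F6, and TESOTf/2,6‑lutidine converts it into 23.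

Step 18 (tethered hydrosilylation). The Si–H group may add to the allylic C7=C8 bond instead, or a platinum hydride may isomerise the skipped diene before the hindered trisubstituted C3a=C4 bond reacts. The fallback sets C3a and C4 by redox correction instead of delivery from oxygen; it sets out from 23 and returns at 29. Hydroboration–oxidation of the more electron‑rich trisubstituted alkene (BH3·SMe2, then NaBO3) gives the C4 alcohol F7 (drawn for β‑face attack; either facial outcome is usable). Dess–Martin oxidation gives the ketone F8. Equilibration of C3a with DBU should favour the trans‑fused ketone F9. NaBH4/CeCl3, attacking anti to the C8a methyl group, should give the 4β‑alcohol F10. Mitsunobu esterification with 28 (PPh3, DIAD) inverts C4 to give the ester F11, and DDQ removes the PMB group to give 29.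

Step 13 (first coupling of the gem‑dichloroalkene). The coupling may not stop at mono‑substitution or may lose its trans‑selectivity, or slow oxidative addition into the vinyl C–Cl bond may let the alkylborane protodeboronate. The fallback fixes the alkene geometry by syn‑hydrometalation instead; it sets out from 6 and returns at 21. Ohira–Bestmann homologation of 6 (dimethyl (1‑diazo‑2‑oxopropyl)phosphonate, K2CO3, MeOH) gives the terminal alkyne F12. LiHMDS and MeI give the methylalkyne F13. Hydrozirconation with Cp2Zr(H)Cl (Zr at the methyl‑bearing carbon) followed by I2 gives the (E)‑alkenyl iodide F14. B‑alkyl Suzuki coupling of F14 with borane 19 (Pd(dppf)Cl2, AsPh3, Cs2CO3, DMF/THF/H2O) gives 21 directly.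

**Further compounds**
F1 | step 16 | ethyl (4Z)‑4‑chloro‑5‑{(1S,2R)‑2‑[(4‑methoxybenzyl)oxy]‑2‑methylcyclopropyl}pent‑4‑enoate | CCOC(=O)CC/C(Cl)=C/[C@@H]1C[C@@]1(C)OCc1ccc(OC)cc1
F2 | step 16 | ethyl (4E)‑5‑{(1S,2R)‑2‑[(4‑methoxybenzyl)oxy]‑2‑methylcyclopropyl}‑4‑methylpent‑4‑enoate | CCOC(=O)CC/C(C)=C/[C@@H]1C[C@@]1(C)OCc1ccc(OC)cc1
F3 | step 16 | (4E)‑N‑methoxy‑5‑{(1S,2R)‑2‑[(4‑methoxybenzyl)oxy]‑2‑methylcyclopropyl}‑N,4‑dimethylpent‑4‑enamide | CON(C)C(=O)CC/C(C)=C/[C@@H]1C[C@@]1(C)OCc1ccc(OC)cc1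
F4 | step 16 | (6E)‑7‑{(1S,2R)‑2‑[(4‑methoxybenzyl)oxy]‑2‑methylcyclopropyl}‑6‑methylhept‑6‑en‑1‑yn‑3‑one | C#CC(=O)CC/C(C)=C/[C@@H]1C[C@@]1(C)OCc1ccc(OC)cc1
F5 | step 16 | (6R,8aR)‑6‑[(4‑methoxybenzyl)oxy]‑6,8a‑dimethyl‑2,5,6,8a‑tetrahydroazulen‑3(1H)‑one | O=C1CC[C@]2(C)C=C[C@](C)(OCc3ccc(OC)cc3)CC=C12
F6 | step 16 | (3R,6R,8aR)‑6‑[(4‑methoxybenzyl)oxy]‑6,8a‑dimethyl‑3‑(propan‑2‑yl)‑1,2,3,5,6,8a‑hexahydroazulen‑3‑ol | CC(C)[C@]1(O)CC[C@]2(C)C=C[C@](C)(OCc3ccc(OC)cc3)CC=C12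
F7 | step 18 | (3R,3aR,4R,6R,8aR)‑6‑[(4‑methoxybenzyl)oxy]‑6,8a‑dimethyl‑3‑(propan‑2‑yl)‑3‑[(triethylsilyl)oxy]‑1,2,3,3a,4,5,6,8a‑octahydroazulen‑4‑ol | CC(C)[C@]1(O[Si](CC)(CC)CC)CC[C@]2(C)C=C[C@](C)(OCc3ccc(OC)cc3)C[C@@H](O)[C@@H]21
F8 | step 18 | (3R,3aS,6R,8aR)‑6‑[(4‑methoxybenzyl)oxy]‑6,8a‑dimethyl‑3‑(propan‑2‑yl)‑3‑[(triethylsilyl)oxy]‑2,3,3a,5,6,8a‑hexahydroazulen‑4(1H)‑one (cis‑fused) | CC(C)[C@]1(O[Si](CC)(CC)CC)CC[C@]2(C)C=C[C@](C)(OCc3ccc(OC)cc3)CC(=O)[C@@H]21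
F9 | step 18 | (3R,3aR,6R,8aR)‑6‑[(4‑methoxybenzyl)oxy]‑6,8a‑dimethyl‑3‑(propan‑2‑yl)‑3‑[(triethylsilyl)oxy]‑2,3,3a,5,6,8a‑hexahydroazulen‑4(1H)‑one (trans‑fused) | CC(C)[C@]1(O[Si](CC)(CC)CC)CC[C@]2(C)C=C[C@](C)(OCc3ccc(OC)cc3)CC(=O)[C@H]21
F10 | step 18 | (3R,3aS,4R,6R,8aR)‑6‑[(4‑methoxybenzyl)oxy]‑6,8a‑dimethyl‑3‑(propan‑2‑yl)‑3‑[(triethylsilyl)oxy]‑1,2,3,3a,4,5,6,8a‑octahydroazulen‑4‑ol | CC(C)[C@]1(O[Si](CC)(CC)CC)CC[C@]2(C)C=C[C@](C)(OCc3ccc(OC)cc3)C[C@@H](O)[C@H]21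
F11 | step 18 | (3R,3aS,4S,6R,8aR)‑6‑[(4‑methoxybenzyl)oxy]‑6,8a‑dimethyl‑3‑(propan‑2‑yl)‑3‑[(triethylsilyl)oxy]‑1,2,3,3a,4,5,6,8a‑octahydroazulen‑4‑yl 4‑[(tert‑butyldimethylsilyl)oxy]benzoate | CC(C)[C@]1(O[Si](CC)(CC)CC)CC[C@]2(C)C=C[C@](C)(OCc3ccc(OC)cc3)C[C@H](OC(=O)c3ccc(O[Si](C)(C)C(C)(C)C)cc3)[C@H]21
F12 | step 13 | (1R,2S)‑2‑ethynyl‑1‑methylcyclopropyl 4‑methoxybenzyl ether | C#C[C@@H]1C[C@@]1(C)OCc1ccc(OC)cc1
F13 | step 13 | (1R,2S)‑1‑methyl‑2‑(prop‑1‑yn‑1‑yl)cyclopropyl 4‑methoxybenzyl ether | CC#C[C@@H]1C[C@@]1(C)OCc1ccc(OC)cc1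
F14 | step 13 | (1R,2S)‑2‑[(1E)‑2‑iodoprop‑1‑en‑1‑yl]‑1‑methylcyclopropyl 4‑methoxybenzyl ether | I/C(C)=C/[C@@H]1C[C@@]1(C)OCc1ccc(OC)cc1
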